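Ring A is disconnected between its ether-bearing carbon 1 and hydroxylated carbon 6: a phloroglucinol with hydroxyls on carbons 2, 4 and 6 of ring A around the ether carbon is a cyclised 3,5-dioxohexanoate. The congested ether between rings A and B is therefore made first, by O-alkylation of a ring B phenol. One operation, the intramolecular Claisen condensation of methyl 6-aryloxy-3,5-dioxohexanoate 11, then closes ring A around that oxygen: the aryloxy-bearing terminal carbon attacks the ester carbon. Rings C to F follow singly by CuI-catalysed etherification with two bromobenzaldehydes, each formyl group becoming the next phenol; global debenzylation ends the route.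

Key step: step 7

Remark: rings are lettered A to F from the 2,4,6-trihydroxyphenyl end, positions on each ring are counted from its ether carbon nearer ring A, and the chain of 11 is counted from the ester carbon (chain carbon 1) to the aryloxy-bearing methylene (chain carbon 6); reagents that only deliver protecting groups or oxygen are named in the steps and carry no number.

Step 1
Reactants: 1 4-bromo-2,6-difluorobenzaldehyde
Product: 2 4-bromo-2,6-bis(benzyloxy)benzaldehyde
Conditions: BnOH (2.4 equiv), NaH (2.3 equiv), THF–DMF, 0 °C → rt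
Reagents that add atoms: benzyl alcohol, OCc1ccccc1
Why: Double SNAr, since both C–F bonds are ortho to the formyl group and fluoride is the best leaving group in addition–elimination, so benzyl oxide should replace them and leave the C–Br bond untouched.

Step 2
Reactants: 2 4-bromo-2,6-bis(benzyloxy)benzaldehyde
Product: 4 4-bromo-2,6-bis(benzyloxy)phenol, via aryl formate 3 (not isolated)
Conditions: mCPBA, CH2Cl2, 0 °C → rt; then K2CO3 (cat.), MeOH, rt
Reagents that add atoms: 3-chloroperoxybenzoic acid (mCPBA), OOC(=O)c1cccc(Cl)c1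
Why: Baeyer–Villiger oxidation of an electron-rich 2,6-dialkoxybenzaldehyde should proceed with aryl migration to the formate, which methanolysis converts into the phenol.

Step 3
Reactants: 4 4-bromo-2,6-bis(benzyloxy)phenol
Product: 5 1,3-bis(benzyloxy)-5-bromo-2-(methoxymethoxy)benzene
Conditions: MOMCl, i-Pr2NEt, CH2Cl2, 0 °C → rt
Reagents that add atoms: chloromethyl methyl ether, COCCl
Why: O-alkylation of the phenol by the reactive α-chloro ether (Williamson-type acetal formation) should be clean even at the flanked hydroxyl.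

Step 4
Reactants: 5 1,3-bis(benzyloxy)-5-bromo-2-(methoxymethoxy)benzene
Product: 6 3,5-bis(benzyloxy)-4-(methoxymethoxy)phenol
Conditions: Pd2(dba)3 (2 mol %), t-BuXPhos (8 mol %), KOH, 1,4-dioxane–H2O, 100 °C; then dilute HCl to pH 6
Reagents that add atoms: potassium hydroxide, [K+].[OH-]
Why: Hydroxylation of an aryl bromide by C–O cross-coupling with hydroxide under Pd2(dba)3/t-BuXPhos catalysis is established for unhindered aryl bromides, and the acetal and benzyl ethers are inert to aqueous base.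

Step 5
Reactants: 6 3,5-bis(benzyloxy)-4-(methoxymethoxy)phenol; 7 2-chloro-N-methoxy-N-methylacetamide
Product: 8 2-[3,5-bis(benzyloxy)-4-(methoxymethoxy)phenoxy]-N-methoxy-N-methylacetamide
Conditions: K2CO3, NaI (cat.), acetone, reflux
Reagents that add atoms: none
Why: Williamson SN2 alkylation of the unhindered phenoxide by the α-chloro amide places the future ether oxygen between rings A and B on the carbon that becomes carbon 1 of ring A.

Step 6
Reactants: 9 methyl acetoacetate; 8 2-[3,5-bis(benzyloxy)-4-(methoxymethoxy)phenoxy]-N-methoxy-N-methylacetamide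
Product: 11 methyl 6-[3,5-bis(benzyloxy)-4-(methoxymethoxy)phenoxy]-3,5-dioxohexanoate, via dilithium dienolate 10 (not isolated)
Conditions: 9 (1.5 equiv), LiN(iPr)2 (3.1 equiv), THF, −78 → 0 °C; then 8, −78 → 0 °C; aq NH4Cl
Reagents that add atoms: none
Why: γ-Acylation of the acetoacetate dianion by an N-methoxy-N-methylamide stops at the chelated tetrahedral adduct, so the acidic 3,5-dioxo ester appears only on quench and cannot consume the dianion, as it would with an enolisable aryloxyacetic ester.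

Step 7
Reactants: 11 methyl 6-[3,5-bis(benzyloxy)-4-(methoxymethoxy)phenoxy]-3,5-dioxohexanoate
Product: 13 2-[3,5-bis(benzyloxy)-4-(methoxymethoxy)phenoxy]benzene-1,3,5-triol, via cyclohexane-1,3,5-trione 12 (not isolated)
Conditions: KOtBu (3.5 equiv), degassed THF (0.02 M), 0 → 50 °C, Ar; then 1 M HCl, 0 °C
Reagents that add atoms: none
Why: With excess KOtBu the chain should rest as its 2,4-dienolate, in which the ester is masked, while proton exchange through t-BuOH populates the isomeric dianion charged at chain carbons 4 and 6, the latter acidified by the aryloxy group, whose ester is free. The carbanion at chain carbon 6 adds to the ester carbonyl (chain carbon 1), methoxide leaves, and trione 12 tautomerises to the phloroglucinolate, an aromatic sink that pulls the equilibria forward. The closest known reactions are the Dieckmann-type Claisen cyclisation of 5-oxo esters to cyclohexane-1,3-diones, the base-induced closure of 3,5-dioxo and 3,5,7-trioxo esters to phloroglucinols, and the terminal C-acylation of β-diketone dianions by esters. Ring A closes in a 6-(enolendo)-exo-trig mode, the new bond joining carbons 1 and 6 of ring A, and no stereocentre is created. The step needs C-acylation to beat lactonisation through the enol oxygen on chain carbon 5 to a 4-hydroxy-2-pyranone; the aryloxy group raises the acidity of chain carbon 6, in the only dianion with a free ester that carbanion is a far better nucleophile than the enolate oxygens, and it is the only carbon that can reach the ester carbon through a six-membered transition state.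

Step 8
Reactants: 13 2-[3,5-bis(benzyloxy)-4-(methoxymethoxy)phenoxy]benzene-1,3,5-triol
Product: 14 2-[3,5-bis(benzyloxy)-4-(methoxymethoxy)phenoxy]benzene-1,3,5-triyl triacetate
Conditions: Ac2O, pyridine, rt
Reagents that add atoms: acetic anhydride, CC(=O)OC(C)=O
Why: Pyridine-promoted O-acetylation of the three phenols is fast and wholly O-selective, and it masks the oxidation-prone triol.

Step 9
Reactants: 14 2-[3,5-bis(benzyloxy)-4-(methoxymethoxy)phenoxy]benzene-1,3,5-triyl triacetate
Product: 15 1,3,5-tris(benzyloxy)-2-[3,5-bis(benzyloxy)-4-(methoxymethoxy)phenoxy]benzene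
Conditions: NaH (6 equiv), BnCl (4 equiv), H2O (3 equiv), DMF, 0 °C → rt
Reagents that add atoms: benzyl chloride, ClCc1ccccc1
Why: Hydroxide made from NaH and water cleaves the aryl acetates one after another and each phenoxide is benzylated as it appears (Williamson ether synthesis), which keeps polyphenoxide, and with it C-benzylation, at a low level.

Step 10
Reactants: 15 1,3,5-tris(benzyloxy)-2-[3,5-bis(benzyloxy)-4-(methoxymethoxy)phenoxy]benzene
Product: 16 2,6-bis(benzyloxy)-4-[2,4,6-tris(benzyloxy)phenoxy]phenol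
Conditions: conc. HCl (cat.), MeOH–THF, 50 °C
Reagents that add atoms: none
Why: Acid-catalysed transacetalisation in methanol removes the methoxymethyl group as dimethoxymethane, while benzyl and diaryl ethers are stable to dilute HCl.

Step 11
Reactants: 17 5-bromo-1,2,3-trimethoxybenzene
Product: 18 6-bromo-2,3,4-trimethoxybenzaldehyde
Conditions: Cl2CHOMe, TiCl4, CH2Cl2, 0 °C → rt; then H2O
Reagents that add atoms: dichloromethyl methyl ether, COC(Cl)Cl; water, O
Why: Rieche formylation, in which the two open positions of 17 are equivalent and each is ortho and para to a methoxy group, so only one aldehyde can form.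

Step 12
Reactants: 18 6-bromo-2,3,4-trimethoxybenzaldehyde
Product: 19 6-bromo-2,3,4-trihydroxybenzaldehyde
Conditions: BBr3 (4 equiv), CH2Cl2, −78 °C → rt; then H2O
Reagents that add atoms: none
Why: BBr3 cleaves aryl methyl ethers by Lewis acid-assisted SN2 demethylation and should leave the aldehyde and the aryl bromide untouched.

Step 13
Reactants: 19 6-bromo-2,3,4-trihydroxybenzaldehyde
Product: 20 2,3,4-tris(benzyloxy)-6-bromobenzaldehyde
Conditions: BnBr (3.6 equiv), K2CO3, DMF, 60 °C
Reagents that add atoms: benzyl bromide, BrCc1ccccc1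
Why: Threefold Williamson benzylation, in which the carbonyl-bonded 2-hydroxyl needs warming in DMF but should react.

Step 14
Reactants: 16 2,6-bis(benzyloxy)-4-[2,4,6-tris(benzyloxy)phenoxy]phenol; 20 2,3,4-tris(benzyloxy)-6-bromobenzaldehyde
Product: 21 2,3,4-tris(benzyloxy)-6-{2,6-bis(benzyloxy)-4-[2,4,6-tris(benzyloxy)phenoxy]phenoxy}benzaldehyde (rings A–B–C aldehyde; formyl on position 2 of ring C)
Conditions: 20 (1.3 equiv), CuI (20 mol %), picolinic acid (40 mol %), K3PO4, DMSO, 90 °C, Ar
Reagents that add atoms: none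
Why: Ullmann-type C–O coupling with the CuI/picolinic acid system, which tolerates 2,6-disubstituted phenols, should form the ether between position 4 of ring B and position 1 of ring C, helped by the ortho-formyl group of 20, whose carbon marks position 2 of ring C, the site of the next oxygen.

Step 15
Reactants: 21 rings A–B–C aldehyde
Product: 23 2,3,4-tris(benzyloxy)-6-{2,6-bis(benzyloxy)-4-[2,4,6-tris(benzyloxy)phenoxy]phenoxy}phenol (rings A–B–C phenol; free hydroxyl on position 2 of ring C), via rings A–B–C formate 22 (not isolated)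
Conditions: mCPBA, CH2Cl2, 0 °C → rt; then K2CO3 (cat.), MeOH, rt
Reagents that add atoms: 3-chloroperoxybenzoic acid (mCPBA), OOC(=O)c1cccc(Cl)c1
Why: Baeyer–Villiger oxidation, in which the electron-rich aryl group flanked by two oxygen-bearing carbons migrates, and methanolysis of the formate frees the phenol on position 2 of ring C that is the next nucleophile.

Step 16
Reactants: 23 rings A–B–C phenol; 2 4-bromo-2,6-bis(benzyloxy)benzaldehyde
Product: 24 rings A–B–C–D aldehyde (23 with the oxygen on position 2 of ring C bonded to position 1 of a 3,5-bis(benzyloxy)-4-formylphenyl ring D)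
Conditions: 2 (1.3 equiv), CuI (20 mol %), picolinic acid (40 mol %), K3PO4, DMSO, 90 °C, Ar
Reagents that add atoms: none
Why: Ullmann-type C–O coupling of the flanked phenol with an unhindered aryl bromide that is activated by its para-formyl group, whose carbon marks position 4 of ring D.

Step 17
Reactants: 24 rings A–B–C–D aldehyde
Product: 26 rings A–B–C–D phenol (24 with hydroxyl in place of formyl on position 4 of ring D), via rings A–B–C–D formate 25 (not isolated)
Conditions: mCPBA, CH2Cl2, 0 °C → rt; then K2CO3 (cat.), MeOH, rt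
Reagents that add atoms: 3-chloroperoxybenzoic acid (mCPBA), OOC(=O)c1cccc(Cl)c1
Why: Baeyer–Villiger oxidation of a 2,6-dialkoxy-4-aryloxybenzaldehyde with aryl migration, followed by methanolysis of the formate, as in step 2.

Step 18
Reactants: 26 rings A–B–C–D phenol; 20 2,3,4-tris(benzyloxy)-6-bromobenzaldehyde
Product: 27 rings A–B–C–D–E aldehyde (26 with the oxygen on position 4 of ring D bonded to position 1 of a 2-formyl-3,4,5-tris(benzyloxy)phenyl ring E)
Conditions: 20 (1.3 equiv), CuI (20 mol %), picolinic acid (40 mol %), K3PO4, DMSO, 90 °C, Ar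
Reagents that add atoms: none
Why: The same Ullmann-type coupling as in step 14, between a 2,6-bis(benzyloxy)phenol and the ortho-formyl aryl bromide, forms the ether between position 4 of ring D and position 1 of ring E.

Step 19
Reactants: 27 rings A–B–C–D–E aldehyde
Product: 29 rings A–B–C–D–E phenol (27 with hydroxyl in place of formyl on position 2 of ring E), via rings A–B–C–D–E formate 28 (not isolated)
Conditions: mCPBA, CH2Cl2, 0 °C → rt; then K2CO3 (cat.), MeOH, rt
Reagents that add atoms: 3-chloroperoxybenzoic acid (mCPBA), OOC(=O)c1cccc(Cl)c1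
Why: Baeyer–Villiger oxidation and formate methanolysis as in step 15 reveal the phenol on position 2 of ring E.

Step 20
Reactants: 29 rings A–B–C–D–E phenol; 2 4-bromo-2,6-bis(benzyloxy)benzaldehyde
Product: 30 rings A–F aldehyde (29 with the oxygen on position 2 of ring E bonded to position 1 of a 3,5-bis(benzyloxy)-4-formylphenyl ring F)
Conditions: 2 (1.5 equiv), CuI (20 mol %), picolinic acid (40 mol %), K3PO4, DMSO, 90 °C, Ar
Reagents that add atoms: none
Why: Ullmann-type C–O coupling as in step 16 forms the ether between position 2 of ring E and position 1 of ring F with the unhindered, formyl-activated bromide.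

Step 21
Reactants: 30 rings A–F aldehyde
Product: 32 pentadeca-O-benzyl hexamer with free hydroxyl on position 4 of ring F, via rings A–F formate 31 (not isolated)
Conditions: mCPBA, CH2Cl2, 0 °C → rt; then K2CO3 (cat.), MeOH, rt
Reagents that add atoms: 3-chloroperoxybenzoic acid (mCPBA), OOC(=O)c1cccc(Cl)c1
Why: Baeyer–Villiger oxidation and formate methanolysis as in step 17 turn the last formyl group into the hydroxyl on position 4 of ring F.

Step 22
Reactants: 32 pentadeca-O-benzyl hexamer
Product: 33 CNP0114537.0 (target)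
Conditions: H2 (1 atm), Pd(OH)2/C, THF–MeOH, rt; filtration and evaporation under Ar
Reagents that add atoms: none
Why: Catalytic hydrogenolysis should cleave all fifteen O-benzyl bonds, while diaryl ether bonds and arene rings are not reduced at room temperature and 1 atm.

Compound list

1 | 4-bromo-2,6-difluorobenzaldehyde | O=Cc1c(F)cc(Br)cc1F | starting material
2 | 4-bromo-2,6-bis(benzyloxy)benzaldehyde | O=Cc1c(OCc2ccccc2)cc(Br)cc1OCc1ccccc1 | intermediate
3 | 4-bromo-2,6-bis(benzyloxy)phenyl formate | O=COc1c(OCc2ccccc2)cc(Br)cc1OCc1ccccc1 | intermediate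
4 | 4-bromo-2,6-bis(benzyloxy)phenol | Oc1c(OCc2ccccc2)cc(Br)cc1OCc1ccccc1 | intermediate
5 | 1,3-bis(benzyloxy)-5-bromo-2-(methoxymethoxy)benzene | COCOc1c(OCc2ccccc2)cc(Br)cc1OCc1ccccc1 | intermediate
6 | 3,5-bis(benzyloxy)-4-(methoxymethoxy)phenol | COCOc1c(OCc2ccccc2)cc(O)cc1OCc1ccccc1 | intermediate
7 | 2-chloro-N-methoxy-N-methylacetamide | CON(C)C(=O)CCl | starting material
8 | 2-[3,5-bis(benzyloxy)-4-(methoxymethoxy)phenoxy]-N-methoxy-N-methylacetamide | CON(C)C(=O)COc1cc(OCc2ccccc2)c(OCOC)c(OCc2ccccc2)c1 | intermediate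
9 | methyl acetoacetate | COC(=O)CC(C)=O | starting material
10 | dilithium dienolate of methyl acetoacetate | [Li+].[Li+].COC([O-])=CC([O-])=C | intermediate
11 | methyl 6-[3,5-bis(benzyloxy)-4-(methoxymethoxy)phenoxy]-3,5-dioxohexanoate | COC(=O)CC(=O)CC(=O)COc1cc(OCc2ccccc2)c(OCOC)c(OCc2ccccc2)c1 | intermediate
12 | 2-[3,5-bis(benzyloxy)-4-(methoxymethoxy)phenoxy]cyclohexane-1,3,5-trione | COCOc1c(OCc2ccccc2)cc(OC2C(=O)CC(=O)CC2=O)cc1OCc1ccccc1 | intermediate
13 | 2-[3,5-bis(benzyloxy)-4-(methoxymethoxy)phenoxy]benzene-1,3,5-triol | Oc1cc(O)c(Oc2cc(OCc3ccccc3)c(OCOC)c(OCc3ccccc3)c2)c(O)c1 | intermediate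
14 | 2-[3,5-bis(benzyloxy)-4-(methoxymethoxy)phenoxy]benzene-1,3,5-triyl triacetate | CC(=O)Oc1cc(OC(C)=O)c(Oc2cc(OCc3ccccc3)c(OCOC)c(OCc3ccccc3)c2)c(OC(C)=O)c1 | intermediate
15 | 1,3,5-tris(benzyloxy)-2-[3,5-bis(benzyloxy)-4-(methoxymethoxy)phenoxy]benzene | COCOc1c(OCc2ccccc2)cc(Oc2c(OCc3ccccc3)cc(OCc3ccccc3)cc2OCc2ccccc2)cc1OCc1ccccc1 | intermediate
16 | 2,6-bis(benzyloxy)-4-[2,4,6-tris(benzyloxy)phenoxy]phenol | Oc1c(OCc2ccccc2)cc(Oc2c(OCc3ccccc3)cc(OCc3ccccc3)cc2OCc2ccccc2)cc1OCc1ccccc1 | intermediate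
17 | 5-bromo-1,2,3-trimethoxybenzene | COc1cc(Br)cc(OC)c1OC | starting material
18 | 6-bromo-2,3,4-trimethoxybenzaldehyde | COc1cc(Br)c(C=O)c(OC)c1OC | intermediate
19 | 6-bromo-2,3,4-trihydroxybenzaldehyde | O=Cc1c(Br)cc(O)c(O)c1O | intermediate
20 | 2,3,4-tris(benzyloxy)-6-bromobenzaldehyde | O=Cc1c(Br)cc(OCc2ccccc2)c(OCc2ccccc2)c1OCc1ccccc1 | intermediate
21 | rings A–B–C aldehyde, 2,3,4-tris(benzyloxy)-6-{2,6-bis(benzyloxy)-4-[2,4,6-tris(benzyloxy)phenoxy]phenoxy}benzaldehyde | O=Cc1c(Oc2c(OCc3ccccc3)cc(Oc3c(OCc4ccccc4)cc(OCc4ccccc4)cc3OCc3ccccc3)cc2OCc2ccccc2)cc(OCc2ccccc2)c(OCc2ccccc2)c1OCc1ccccc1 | intermediate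
22 | rings A–B–C formate (formate ester of 23) | O=COc1c(Oc2c(OCc3ccccc3)cc(Oc3c(OCc4ccccc4)cc(OCc4ccccc4)cc3OCc3ccccc3)cc2OCc2ccccc2)cc(OCc2ccccc2)c(OCc2ccccc2)c1OCc1ccccc1 | intermediate
23 | rings A–B–C phenol, 2,3,4-tris(benzyloxy)-6-{2,6-bis(benzyloxy)-4-[2,4,6-tris(benzyloxy)phenoxy]phenoxy}phenol | Oc1c(Oc2c(OCc3ccccc3)cc(Oc3c(OCc4ccccc4)cc(OCc4ccccc4)cc3OCc3ccccc3)cc2OCc2ccccc2)cc(OCc2ccccc2)c(OCc2ccccc2)c1OCc1ccccc1 | intermediate
24 | rings A–B–C–D aldehyde (formyl on position 4 of ring D, benzyloxy on positions 3 and 5, position 1 bonded to the oxygen on position 2 of ring C) | O=Cc1c(OCc2ccccc2)cc(Oc2c(Oc3c(OCc4ccccc4)cc(Oc4c(OCc5ccccc5)cc(OCc5ccccc5)cc4OCc4ccccc4)cc3OCc3ccccc3)cc(OCc3ccccc3)c(OCc3ccccc3)c2OCc2ccccc2)cc1OCc1ccccc1 | intermediate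
25 | rings A–B–C–D formate (formate ester of 26) | O=COc1c(OCc2ccccc2)cc(Oc2c(Oc3c(OCc4ccccc4)cc(Oc4c(OCc5ccccc5)cc(OCc5ccccc5)cc4OCc4ccccc4)cc3OCc3ccccc3)cc(OCc3ccccc3)c(OCc3ccccc3)c2OCc2ccccc2)cc1OCc1ccccc1 | intermediate
26 | rings A–B–C–D phenol (free hydroxyl on position 4 of ring D) | Oc1c(OCc2ccccc2)cc(Oc2c(Oc3c(OCc4ccccc4)cc(Oc4c(OCc5ccccc5)cc(OCc5ccccc5)cc4OCc4ccccc4)cc3OCc3ccccc3)cc(OCc3ccccc3)c(OCc3ccccc3)c2OCc2ccccc2)cc1OCc1ccccc1 | intermediate
27 | rings A–B–C–D–E aldehyde (formyl on position 2 of ring E, benzyloxy on positions 3, 4 and 5, position 1 bonded to the oxygen on position 4 of ring D) | O=Cc1c(Oc2c(OCc3ccccc3)cc(Oc3c(Oc4c(OCc5ccccc5)cc(Oc5c(OCc6ccccc6)cc(OCc6ccccc6)cc5OCc5ccccc5)cc4OCc4ccccc4)cc(OCc4ccccc4)c(OCc4ccccc4)c3OCc3ccccc3)cc2OCc2ccccc2)cc(OCc2ccccc2)c(OCc2ccccc2)c1OCc1ccccc1 | intermediate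
28 | rings A–B–C–D–E formate (formate ester of 29) | O=COc1c(Oc2c(OCc3ccccc3)cc(Oc3c(Oc4c(OCc5ccccc5)cc(Oc5c(OCc6ccccc6)cc(OCc6ccccc6)cc5OCc5ccccc5)cc4OCc4ccccc4)cc(OCc4ccccc4)c(OCc4ccccc4)c3OCc3ccccc3)cc2OCc2ccccc2)cc(OCc2ccccc2)c(OCc2ccccc2)c1OCc1ccccc1 | intermediate
29 | rings A–B–C–D–E phenol (free hydroxyl on position 2 of ring E) | Oc1c(Oc2c(OCc3ccccc3)cc(Oc3c(Oc4c(OCc5ccccc5)cc(Oc5c(OCc6ccccc6)cc(OCc6ccccc6)cc5OCc5ccccc5)cc4OCc4ccccc4)cc(OCc4ccccc4)c(OCc4ccccc4)c3OCc3ccccc3)cc2OCc2ccccc2)cc(OCc2ccccc2)c(OCc2ccccc2)c1OCc1ccccc1 | intermediate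
30 | rings A–F aldehyde (formyl on position 4 of ring F, benzyloxy on positions 3 and 5, position 1 bonded to the oxygen on position 2 of ring E) | O=Cc1c(OCc2ccccc2)cc(Oc2c(Oc3c(OCc4ccccc4)cc(Oc4c(Oc5c(OCc6ccccc6)cc(Oc6c(OCc7ccccc7)cc(OCc7ccccc7)cc6OCc6ccccc6)cc5OCc5ccccc5)cc(OCc5ccccc5)c(OCc5ccccc5)c4OCc4ccccc4)cc3OCc3ccccc3)cc(OCc3ccccc3)c(OCc3ccccc3)c2OCc2ccccc2)cc1OCc1ccccc1 | intermediate
31 | rings A–F formate (formate ester of 32) | O=COc1c(OCc2ccccc2)cc(Oc2c(Oc3c(OCc4ccccc4)cc(Oc4c(Oc5c(OCc6ccccc6)cc(Oc6c(OCc7ccccc7)cc(OCc7ccccc7)cc6OCc6ccccc6)cc5OCc5ccccc5)cc(OCc5ccccc5)c(OCc5ccccc5)c4OCc4ccccc4)cc3OCc3ccccc3)cc(OCc3ccccc3)c(OCc3ccccc3)c2OCc2ccccc2)cc1OCc1ccccc1 | intermediate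
32 | pentadeca-O-benzyl hexamer with free hydroxyl on position 4 of ring F | Oc1c(OCc2ccccc2)cc(Oc2c(Oc3c(OCc4ccccc4)cc(Oc4c(Oc5c(OCc6ccccc6)cc(Oc6c(OCc7ccccc7)cc(OCc7ccccc7)cc6OCc6ccccc6)cc5OCc5ccccc5)cc(OCc5ccccc5)c(OCc5ccccc5)c4OCc4ccccc4)cc3OCc3ccccc3)cc(OCc3ccccc3)c(OCc3ccccc3)c2OCc2ccccc2)cc1OCc1ccccc1 | intermediate
33 | CNP0114537.0 | Oc1cc(O)c(Oc2cc(O)c(Oc3cc(O)c(O)c(O)c3Oc3cc(O)c(Oc4cc(O)c(O)c(O)c4Oc4cc(O)c(O)c(O)c4)c(O)c3)c(O)c2)c(O)c1 | target

Total step count: 22. Longest linear sequence: 19 steps (steps 1–10 and 14–22, counted from 1).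

Steps most likely to fail

Step 7. The closure has not been run on a chain whose nucleophilic end carries an aryloxy group. O-acylation through the enol oxygen on chain carbon 5 (lactonisation to a 4-hydroxy-2-pyranone), or intermolecular condensation of the polyenolate, may outrun the attack of chain carbon 6 on the ester. The fallback makes the ether between rings A and B by the coupling chemistry used later in the route; it sets out from 2 and returns at 16. Purchased 1,3,5-tris(benzyloxy)benzene would be formylated (POCl3, DMF, Vilsmeier–Haack) to 2,4,6-tris(benzyloxy)benzaldehyde F1. Oxidation with mCPBA would give 2,4,6-tris(benzyloxy)phenyl formate F2, and methanolysis 2,4,6-tris(benzyloxy)phenol F3. Coupling of F3 with bromide 2 (CuI, picolinic acid, K3PO4, DMSO, 90 °C) should give 2,6-bis(benzyloxy)-4-[2,4,6-tris(benzyloxy)phenoxy]benzaldehyde F4. Baeyer–Villiger oxidation of F4 to 2,6-bis(benzyloxy)-4-[2,4,6-tris(benzyloxy)phenoxy]phenyl formate F5 and methanolysis then deliver 16.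

Step 14 (the same concern returns in step 18). C–O bond formation from the phenoxide of a phenol flanked by two benzyloxy groups may be slow under CuI catalysis, so that reduction of the bromide or loss of catalyst takes over. The fallback replaces catalysis by SNAr on a fluoride; it sets out from 16 and returns at 21. Purchased 5-fluoro-1,2,3-trimethoxybenzene would be taken through the operations of steps 11 to 13: Rieche formylation to 6-fluoro-2,3,4-trimethoxybenzaldehyde F6, BBr3 demethylation to 6-fluoro-2,3,4-trihydroxybenzaldehyde F7, and benzylation to 2,3,4-tris(benzyloxy)-6-fluorobenzaldehyde F8. The phenoxide of 16 would then displace the fluoride ortho to the formyl group (Cs2CO3, DMSO, 110 °C) to give 21. For step 18 the same fluoride would be used with 26 to reach 27.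

Step 9. If deacetylation runs ahead of alkylation, polyphenoxide builds up and benzylation at the two unsubstituted carbons of ring A (positions 3 and 5) competes with O-benzylation. The fallback avoids free phenoxide altogether; it sets out from 13 and returns at 15. Triol 13 would be tris-O-benzylated directly by a Mitsunobu reaction (BnOH, PPh3, diisopropyl azodicarboxylate, THF, 0 °C → rt), in which the phenols react as oxygen nucleophiles toward the alkoxyphosphonium ion; no new compound arises (F0).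

Further compounds

F1 | step 7 | 2,4,6-tris(benzyloxy)benzaldehyde | O=Cc1c(OCc2ccccc2)cc(OCc2ccccc2)cc1OCc1ccccc1
F2 | step 7 | 2,4,6-tris(benzyloxy)phenyl formate | O=COc1c(OCc2ccccc2)cc(OCc2ccccc2)cc1OCc1ccccc1
F3 | step 7 | 2,4,6-tris(benzyloxy)phenol | Oc1c(OCc2ccccc2)cc(OCc2ccccc2)cc1OCc1ccccc1
F4 | step 7 | 2,6-bis(benzyloxy)-4-[2,4,6-tris(benzyloxy)phenoxy]benzaldehyde | O=Cc1c(OCc2ccccc2)cc(Oc2c(OCc3ccccc3)cc(OCc3ccccc3)cc2OCc2ccccc2)cc1OCc1ccccc1
F5 | step 7 | 2,6-bis(benzyloxy)-4-[2,4,6-tris(benzyloxy)phenoxy]phenyl formate | O=COc1c(OCc2ccccc2)cc(Oc2c(OCc3ccccc3)cc(OCc3ccccc3)cc2OCc2ccccc2)cc1OCc1ccccc1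
F6 | step 14 | 6-fluoro-2,3,4-trimethoxybenzaldehyde | COc1cc(F)c(C=O)c(OC)c1OC
F7 | step 14 | 6-fluoro-2,3,4-trihydroxybenzaldehyde | O=Cc1c(F)cc(O)c(O)c1O
F8 | step 14 | 2,3,4-tris(benzyloxy)-6-fluorobenzaldehyde | O=Cc1c(F)cc(OCc2ccccc2)c(OCc2ccccc2)c1OCc1ccccc1
F0 | step 9 | none | none
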